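**Retrosynthetic overview** (isocoumarin numbering; ring A = carbocycle C4a–C8a, ring B = δ-lactone)
- Aspergimarin C ⇒ its primary silyl ether ⇒ ring B is cut at C4–C4a. C4 becomes the CH2 of a CH2CO2H group, a traceless radical handle. Ring A is raised to the quinone level, which gives an open-chain quinone ester acid.
- Enabling feature: O5 and O8 are para on ring A, so ring A is a masked 1,4-benzoquinone. In that quinone C4a–H is the free β-carbon of both the C8 carbonyl and the C1 ester. The excited quinone can oxidise the carboxylate on C4.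
- The C1–O2 ester comes from gentisic acid (as its dibenzyl ether) and a β-hydroxy ester. C3 comes from (R)-BINAP/Ru hydrogenation of a β-keto ester, itself made from an aldehyde and benzyl diazoacetate.
- The aldehyde comes from the ester of (S)-hept-6-en-2-ol with O-silylated (R)-mevalonic acid. (S)-Propylene oxide supplies C4′ and (R)-mevalonolactone supplies C3″, so both centres come from the chiral pool.
- Ring order: ring A is bought and passes through the quinone. Ring B is the only ring formed.

Key step: step 11

Remark: side-chain carbons are C1′–C5′ (carbinol C4′), mevalonyl carbons are C1″–C5″ (carbinol C3″), and TBS = tert-butyldimethylsilyl.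

**Step 1**
Reactants: 1 (R)-mevalonolactone
Product: 4 (3R)-5-(tert-butyldimethylsilyloxy)-3-hydroxy-3-methylpentanoic acid, via potassium mevalonate 2 (not isolated), via bis-silyl mevalonate 3 (not isolated)
Conditions: KOH (1.0 equiv), MeOH/H2O, rt, evaporate; TBSCl (2.3 equiv), imidazole, DMF, rt; then MeOH/H2O, rt
Reagents that add atoms: potassium hydroxide [K+].[OH-]; tert-butyldimethylsilyl chloride CC(C)(C)[Si](C)(C)Cl
Why: Saponification opens the δ-lactone, silylation caps the carboxylate and the primary hydroxyl but not the hindered tertiary one, and aqueous methanol cleaves only the labile silyl ester, so the (R) centre C3″ is carried unchanged from the chiral pool.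

**Step 2**
Reactants: 5 gentisic acid
Product: 6 benzyl 2,5-bis(benzyloxy)benzoate
Conditions: BnBr (3.3 equiv), K2CO3, DMF, 60 °C
Reagents that add atoms: benzyl bromide BrCc1ccccc1
Why: Williamson ether synthesis at both phenols and alkylation of the carboxylate should proceed together under standard conditions.

**Step 3**
Reactants: 6 benzyl 2,5-bis(benzyloxy)benzoate
Product: 7 2,5-bis(benzyloxy)benzoic acid
Conditions: KOH, THF/MeOH/H2O, 60 °C; then 1 M HCl
Reagents that add atoms: potassium hydroxide [K+].[OH-]
Why: Saponification cleaves only the benzyl ester, since aryl benzyl ethers are inert to base.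

**Step 4**
Reactants: 8 (S)-propylene oxide; 9 but-3-enylmagnesium bromide
Product: 10 (2S)-hept-6-en-2-ol
Conditions: CuI (10 mol %), THF, −30 to 0 °C; 1 M HCl work-up
Reagents that add atoms: none
Why: Copper-catalysed Grignard opening of the epoxide is an SN2 attack at the unsubstituted carbon, so the C–O bond of the stereocentre is untouched and C4′ keeps the (S) configuration of the epoxide.

**Step 5**
Reactants: 10 (2S)-hept-6-en-2-ol; 4 (3R)-5-(tert-butyldimethylsilyloxy)-3-hydroxy-3-methylpentanoic acid
Product: 11 (2S)-hept-6-en-2-yl (3R)-5-(tert-butyldimethylsilyloxy)-3-hydroxy-3-methylpentanoate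
Conditions: EDC·HCl (1.3 equiv), DMAP (0.3 equiv), CH2Cl2, 0 °C to rt
Reagents that add atoms: none
Why: Steglich-type carbodiimide esterification transfers the acyl group to the alcohol oxygen with retention at C4′, and the tertiary hydroxyl of the acid is too hindered to compete.

**Step 6**
Reactants: 11 (2S)-hept-6-en-2-yl (3R)-5-(tert-butyldimethylsilyloxy)-3-hydroxy-3-methylpentanoate
Product: 12 (2S)-6-oxohexan-2-yl (3R)-5-(tert-butyldimethylsilyloxy)-3-hydroxy-3-methylpentanoate
Conditions: O3, CH2Cl2, −78 °C; then Me2S, −78 °C to rt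
Reagents that add atoms: ozone [O-][O+]=O
Why: Ozonolysis with reductive work-up cuts the only C=C bond to the aldehyde that becomes C3, while esters, silyl ether and tertiary alcohol are inert.

**Step 7**
Reactants: 12 (2S)-6-oxohexan-2-yl (3R)-5-(tert-butyldimethylsilyloxy)-3-hydroxy-3-methylpentanoate; 13 benzyl diazoacetate
Product: 14 benzyl (7S)-7-{[(3R)-5-(tert-butyldimethylsilyloxy)-3-hydroxy-3-methylpentanoyl]oxy}-3-oxooctanoate
Conditions: SnCl2 (10 mol %), CH2Cl2, rt
Reagents that add atoms: none
Why: In the Roskamp reaction the diazo carbon adds to the Lewis-acid-activated aliphatic aldehyde, and a 1,2-hydride shift with loss of nitrogen gives the β-keto ester, which brings in C4 and its carboxyl handle.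

**Step 8**
Reactants: 14 benzyl (7S)-7-{[(3R)-5-(tert-butyldimethylsilyloxy)-3-hydroxy-3-methylpentanoyl]oxy}-3-oxooctanoate
Product: 15 benzyl (3R,7S)-3-hydroxy-7-{[(3R)-5-(tert-butyldimethylsilyloxy)-3-hydroxy-3-methylpentanoyl]oxy}octanoate
Conditions: RuCl2[(R)-BINAP] (1 mol %), H2 (10 bar), EtOH/CH2Cl2, 45 °C
Reagents that add atoms: none
Why: Noyori asymmetric hydrogenation reduces only the chelating β-keto ester, and the (R)-BINAP ligand sets C3 as (R) under catalyst control, the same sense as for simple 3-oxoalkanoates.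

**Step 9**
Reactants: 15 benzyl (3R,7S)-3-hydroxy-7-{[(3R)-5-(tert-butyldimethylsilyloxy)-3-hydroxy-3-methylpentanoyl]oxy}octanoate; 7 2,5-bis(benzyloxy)benzoic acid
Product: 16 benzyl (3R,7S)-3-{[2,5-bis(benzyloxy)benzoyl]oxy}-7-{[(3R)-5-(tert-butyldimethylsilyloxy)-3-hydroxy-3-methylpentanoyl]oxy}octanoate
Conditions: EDC·HCl (1.5 equiv), DMAP (0.2 equiv), CH2Cl2, 0 °C
Reagents that add atoms: none
Why: Steglich-type esterification forms the C1–O2 bond at the only unhindered hydroxyl with retention at C3, and the low temperature and small amount of DMAP hold back E1cB loss of the new acyloxy group.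

**Step 10**
Reactants: 16 benzyl (3R,7S)-3-{[2,5-bis(benzyloxy)benzoyl]oxy}-7-{[(3R)-5-(tert-butyldimethylsilyloxy)-3-hydroxy-3-methylpentanoyl]oxy}octanoate
Product: 17 (3R,7S)-3-[(2,5-dihydroxybenzoyl)oxy]-7-{[(3R)-5-(tert-butyldimethylsilyloxy)-3-hydroxy-3-methylpentanoyl]oxy}octanoic acid
Conditions: H2 (1 atm), Pd/C (10 %), EtOAc, rt
Reagents that add atoms: none
Why: Neutral hydrogenolysis removes the two aryl benzyl ethers and the benzyl ester in one operation and leaves alkyl esters, the silyl ether and all stereocentres untouched.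

**Step 11**
Reactants: 17 (3R,7S)-3-[(2,5-dihydroxybenzoyl)oxy]-7-{[(3R)-5-(tert-butyldimethylsilyloxy)-3-hydroxy-3-methylpentanoyl]oxy}octanoic acid
Product: 19 5″-O-TBS aspergimarin C, via quinone acid 18 (not isolated)
Conditions: PhI(OAc)2 (1.0 equiv), CH2Cl2, 0 °C, dark; evaporate from toluene; 2,4,6-collidine (2 equiv), degassed MeCN (0.5 mM), 440 nm LEDs, 20 °C; aq. NaH2PO4
Reagents that add atoms: none
Why: Proposed new method: PhI(OAc)2 dehydrogenates the hydroquinone of 17 to quinone 18, and blue light then excites ring A to its n,π* triplet, a strong one-electron oxidant that takes an electron from the collidine-paired carboxylate on C4; the acyloxy radical loses CO2 at once, the primary C4 radical and the semiquinone radical anion of the same molecule combine at C4a, and the dienolate tautomerises to the aromatic 5,8-diol, so the photochemical event is redox neutral and sheds only CO2. The closest known reaction types are the photodecarboxylative cyclisation of ω-phthalimidoalkanoates (the same sequence of electron transfer, decarboxylation and biradical C–C closure) and the Minisci-type decarboxylative alkylation of quinones with AgNO3 and persulfate, which shows that primary alkyl radicals attack the free carbon of a quinone. Ring B closes in the 6-endo-trig mode on the C4a=C8a double bond. No stereocentre is formed, and C3, C4′ and C3″ are spectators because the radical sits on C4 and a β-acyloxyalkyl radical does not fragment. The step needs attack at C4a only: C4a is the one unsubstituted β-carbon of two acceptor groups (C8=O and C1=O), 5-exo attack at C8a would build a quaternary α-carbon in a strained spiro γ-lactone, attack at O8 or O5 would need seven- or eight-membered rings, and C6 and C7 are out of reach. Because the radical is generated within one molecule the reaction can be run at high dilution, which leaves time for the slow turn of the ester from its Z to the E conformer that closure requires and holds back addition to a second quinone, while aprotic acetonitrile and the proton-free semiquinone anion suppress hydrogen transfer to C4.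

**Step 12**
Reactants: 19 5″-O-TBS aspergimarin C
Product: 20 aspergimarin C
Conditions: HF·pyridine, excess pyridine, THF, 0 °C, argon
Reagents that add atoms: none
Why: Buffered fluoride desilylation cleaves the primary silyl ether quickly at low temperature without touching the three esters or any stereocentre.

**Compound list**
1 | (R)-mevalonolactone | O=C1C[C@](C)(O)CCO1 | starting material
2 | potassium (3R)-3,5-dihydroxy-3-methylpentanoate | [K+].[O-]C(=O)C[C@](C)(O)CCO | intermediate
3 | tert-butyldimethylsilyl (3R)-5-(tert-butyldimethylsilyloxy)-3-hydroxy-3-methylpentanoate | CC(C)(C)[Si](C)(C)OC(=O)C[C@](C)(O)CCO[Si](C)(C)C(C)(C)C | intermediate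
4 | (3R)-5-(tert-butyldimethylsilyloxy)-3-hydroxy-3-methylpentanoic acid | OC(=O)C[C@](C)(O)CCO[Si](C)(C)C(C)(C)C | intermediate
5 | gentisic acid (2,5-dihydroxybenzoic acid) | OC(=O)c1cc(O)ccc1O | starting material
6 | benzyl 2,5-bis(benzyloxy)benzoate | O=C(OCc1ccccc1)c1cc(OCc2ccccc2)ccc1OCc1ccccc1 | intermediate
7 | 2,5-bis(benzyloxy)benzoic acid | OC(=O)c1cc(OCc2ccccc2)ccc1OCc1ccccc1 | intermediate
8 | (S)-propylene oxide | C[C@H]1CO1 | starting material
9 | but-3-enylmagnesium bromide | C=CCC[Mg]Br | starting material
10 | (2S)-hept-6-en-2-ol | C[C@@H](CCCC=C)O | intermediate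
11 | (2S)-hept-6-en-2-yl (3R)-5-(TBS-oxy)-3-hydroxy-3-methylpentanoate | C[C@@H](CCCC=C)OC(=O)C[C@](C)(O)CCO[Si](C)(C)C(C)(C)C | intermediate
12 | (2S)-6-oxohexan-2-yl (3R)-5-(TBS-oxy)-3-hydroxy-3-methylpentanoate | C[C@@H](CCCC=O)OC(=O)C[C@](C)(O)CCO[Si](C)(C)C(C)(C)C | intermediate
13 | benzyl diazoacetate | [N-]=[N+]=CC(=O)OCc1ccccc1 | starting material
14 | benzyl (7S)-7-{[(3R)-5-(TBS-oxy)-3-hydroxy-3-methylpentanoyl]oxy}-3-oxooctanoate | C[C@@H](CCCC(=O)CC(=O)OCc1ccccc1)OC(=O)C[C@](C)(O)CCO[Si](C)(C)C(C)(C)C | intermediate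
15 | benzyl (3R,7S)-3-hydroxy-7-{[(3R)-5-(TBS-oxy)-3-hydroxy-3-methylpentanoyl]oxy}octanoate | C[C@@H](CCC[C@@H](O)CC(=O)OCc1ccccc1)OC(=O)C[C@](C)(O)CCO[Si](C)(C)C(C)(C)C | intermediate
16 | benzyl (3R,7S)-3-{[2,5-bis(benzyloxy)benzoyl]oxy}-7-{[(3R)-5-(TBS-oxy)-3-hydroxy-3-methylpentanoyl]oxy}octanoate | C[C@@H](CCC[C@@H](OC(=O)c1cc(OCc2ccccc2)ccc1OCc1ccccc1)CC(=O)OCc1ccccc1)OC(=O)C[C@](C)(O)CCO[Si](C)(C)C(C)(C)C | intermediate
17 | (3R,7S)-3-[(2,5-dihydroxybenzoyl)oxy]-7-{[(3R)-5-(TBS-oxy)-3-hydroxy-3-methylpentanoyl]oxy}octanoic acid | C[C@@H](CCC[C@@H](OC(=O)c1cc(O)ccc1O)CC(=O)O)OC(=O)C[C@](C)(O)CCO[Si](C)(C)C(C)(C)C | intermediate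
18 | (3R,7S)-3-[(3,6-dioxocyclohexa-1,4-diene-1-carbonyl)oxy]-7-{[(3R)-5-(TBS-oxy)-3-hydroxy-3-methylpentanoyl]oxy}octanoic acid | C[C@@H](CCC[C@@H](OC(=O)C1=CC(=O)C=CC1=O)CC(=O)O)OC(=O)C[C@](C)(O)CCO[Si](C)(C)C(C)(C)C | intermediate
19 | 5″-O-TBS aspergimarin C | C[C@@H](CCC[C@@H]1Cc2c(O)ccc(O)c2C(=O)O1)OC(=O)C[C@](C)(O)CCO[Si](C)(C)C(C)(C)C | intermediate
20 | aspergimarin C | C[C@@H](CCC[C@@H]1Cc2c(O)ccc(O)c2C(=O)O1)OC(=O)C[C@](C)(O)CCO | target

**Step count**
Total step count: 12. Longest linear sequence: 9 steps (steps 4 to 12 from 8, or step 1 and steps 5 to 12 from 1).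

**Steps most likely to fail**

**Step 11.**
- What may go wrong: back electron transfer may outrun decarboxylation. The primary radical may also be lost before the ester has turned into the conformer needed for closure. The loss channels are hydrogen abstraction, 1,2-acyloxy migration (Surzur–Tanner rearrangement) and addition to a second quinone molecule.
- Fallback (known chemistry, sets out from 11 and 7, comes back at 19): alkene 11 is epoxidised with mCPBA to the epoxide mixture F1. Hydrolytic kinetic resolution with (R,R)-(salen)Co(OAc) and 0.55 equiv of water leaves the (R)-epoxide F2. The other diastereomer is turned into the diol F3, which is removed by chromatography. Acid 7 and F2 are then joined with Pd(OAc)2, N-acetyl-tert-leucine and KOAc in HFIP at 75 °C. This is the carboxylate-directed ortho C–H alkylation of a benzoic acid with a terminal epoxide followed by lactonisation, with retention at C3, and it gives the dibenzyl lactone F4. Hydrogenolysis (H2, Pd/C, EtOAc) leads to 19.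

**Step 8.**
- What may go wrong: acid traces from the ruthenium halide precatalyst may strip the silyl ether or exchange the benzyl ester with the alcohol solvent. Facial selectivity may also be incomplete.
- Fallback (sets out from 12, comes back at 15, and replaces steps 7 and 8): a catalytic asymmetric Mukaiyama aldol addition of 1-(benzyloxy)-1-(trimethylsilyloxy)ethene to aldehyde 12 is run with Ti(OiPr)4 and the BINOL enantiomer that opens the Si face. It gives the silylated aldol F5. Citric acid in methanol removes only the trimethylsilyl ether and gives 15.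

**Step 12.**
- What may go wrong: once the silyl group is gone, the primary hydroxyl may add to the neighbouring ester carbonyl. The acyl unit would then be lost as its six-membered lactone, a process that the acidic phenols can assist. The free hydroquinone may also be oxidised by air in the pyridine medium.
- Fallback (sets out from 16, comes back at 20): the deprotection is moved ahead of the ring closure, so that nothing follows the key step. HF·pyridine on 16 gives the primary alcohol F6. Hydrogenolysis gives the hydroquinone acid F7. The conditions of step 11 lead through the quinone acid F8 directly to 20.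

**Further compounds**
F1 | step 11 | (2S)-5-(oxiran-2-yl)pentan-2-yl (3R)-5-(TBS-oxy)-3-hydroxy-3-methylpentanoate, mixture at the oxirane carbon | C[C@@H](CCCC1CO1)OC(=O)C[C@](C)(O)CCO[Si](C)(C)C(C)(C)C
F2 | step 11 | (2S)-5-[(2R)-oxiran-2-yl]pentan-2-yl (3R)-5-(TBS-oxy)-3-hydroxy-3-methylpentanoate | C[C@@H](CCC[C@@H]1CO1)OC(=O)C[C@](C)(O)CCO[Si](C)(C)C(C)(C)C
F3 | step 11 | (2S,6S)-6,7-dihydroxyheptan-2-yl (3R)-5-(TBS-oxy)-3-hydroxy-3-methylpentanoate | C[C@@H](CCC[C@H](O)CO)OC(=O)C[C@](C)(O)CCO[Si](C)(C)C(C)(C)C
F4 | step 11 | 5,8-di-O-benzyl-5″-O-TBS aspergimarin C | C[C@@H](CCC[C@@H]1Cc2c(OCc3ccccc3)ccc(OCc3ccccc3)c2C(=O)O1)OC(=O)C[C@](C)(O)CCO[Si](C)(C)C(C)(C)C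
F5 | step 8 | benzyl (3R,7S)-3-(trimethylsilyloxy)-7-{[(3R)-5-(TBS-oxy)-3-hydroxy-3-methylpentanoyl]oxy}octanoate | C[C@@H](CCC[C@@H](O[Si](C)(C)C)CC(=O)OCc1ccccc1)OC(=O)C[C@](C)(O)CCO[Si](C)(C)C(C)(C)C
F6 | step 12 | benzyl (3R,7S)-3-{[2,5-bis(benzyloxy)benzoyl]oxy}-7-{[(3R)-3,5-dihydroxy-3-methylpentanoyl]oxy}octanoate | C[C@@H](CCC[C@@H](OC(=O)c1cc(OCc2ccccc2)ccc1OCc1ccccc1)CC(=O)OCc1ccccc1)OC(=O)C[C@](C)(O)CCO
F7 | step 12 | (3R,7S)-3-[(2,5-dihydroxybenzoyl)oxy]-7-{[(3R)-3,5-dihydroxy-3-methylpentanoyl]oxy}octanoic acid | C[C@@H](CCC[C@@H](OC(=O)c1cc(O)ccc1O)CC(=O)O)OC(=O)C[C@](C)(O)CCO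
F8 | step 12 | (3R,7S)-3-[(3,6-dioxocyclohexa-1,4-diene-1-carbonyl)oxy]-7-{[(3R)-3,5-dihydroxy-3-methylpentanoyl]oxy}octanoic acid | C[C@@H](CCC[C@@H](OC(=O)C1=CC(=O)C=CC1=O)CC(=O)O)OC(=O)C[C@](C)(O)CCO
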